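The product of each hand is substrate of that hand gone, so the first question is which hand goes faster when a single-handed partner meets a racemate in a closed flask that holds a solid reagent and a protic impurity.

| setting | violet | blue | north-east | south-west |
|---|---|---|---|---|
| left-handed substrate | 10 mM | 10 mM | 10 mM | 10 mM |
| right-handed substrate | 10 mM | 10 mM | 10 mM | 10 mM |
| solid reagent | 0.87 equiv | 2.5 equiv | 3.00 equiv | 1.50 equiv |
| protic impurity | 10 mM | 10 mM | 10.0 mM | 10.0 mM |
| remark | run made earlier | run made earlier |  |  |
| time |  |  | 40 h | 40 h |

| run | time / h | right-handed substrate / % | left-handed substrate / % |
|---|---|---|---|
| violet | 6.00 | 48 | 44 |
| violet | 12.0 | 47 | 40 |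
| violet | 15.0 | 43 | 39 |
| violet | 25.0 | 43 | 39 |
| violet | 30.0 | 45 | 43 |
| violet | 40.0 | 46 | 37 |
| blue | 3.00 | 48 | 46 |
| blue | 5.00 | 46 | 45 |
| blue | 8.00 | 43 | 36 |
| blue | 12.0 | 38 | 29 |
| blue | 15.0 | 37 | 25 |
| blue | 25.0 | 35 | 23 |
| blue | 40.0 | 33 | 23 |

(readings scatter by 1.5 percentage points)

- partner is single-handed; left-handed substrate and right-handed substrate are mirror images of each other, charged as a racemate, each of them at the stated concentration
- solid reagent is a solid; its amount is given per volume of the solution
- at the start none of the solid reagent is in solution
- an excess is the difference of the two amounts in percent of their sum
- an excess is below zero if the other one leads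
- the handed part of partner does not stay in what it makes, so the products of the two hands are mirror images too

- the winner by excess of right-handed substrate over left-handed substrate among what is left of the two; "neither" if no more than 2 percentage points parts them (north-east / south-west / neither)
- excess of right-handed substrate over left-handed substrate among what is left of the two at the end, north-east
- excess of right-handed substrate over left-handed substrate among what is left of the two at the end, south-west

Which hand goes faster? The left-handed one, since the blue run ends with less left-handed substrate, 23%, than right-handed substrate, 33%.

By how much, when nobody has seen the partner's level rise and fall? Suppose each hand is lost in proportion to its own amount and to the partner's level. Then the partner's curve may be replaced by its mean, that mean times the time is an exposure common to the two hands, and the logarithm of a hand's starting share over what remains is that exposure times the hand's rate constant.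

What error does the mean bring? On that supposition, none in the ratio of the two logarithms, where the same exposure stands above and below and cancels. From the means of the blue readings from 15.0 h on, the left-handed logarithm over the right-handed one comes to 2.10, and this ratio is the selectivity factor, the left-handed loss over the right-handed at equal amounts.

And the weak spot? The last blue reading by itself gives 1.87, which shows what a scatter of 1.5 percentage points can do. Worse, the factor gives no exposure, so I scale the final blue exposure with the charge of solid reagent, a rough step. That leaves right-handed substrate at 30.4% in north-east and 39.0% in south-west, and the factor turns these into my excesses of 26.7% and 13.6%.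

The forecast names north-east as winner, with 23% there and 12% in south-west, and says of itself: “This is an empirical extrapolation, not a fitted mechanism.” My north-east figure is higher than the forecast's.

The flask gives north-east as winner, with 30.6% there and 12.6% in south-west.

    partner + left-handed substrate → left-handed product (k = 5.01 M⁻¹ h⁻¹)
    solid reagent ⇌ partner, rate k2*(cs2 - [partner]) while solid is left; crystals form when [partner] > cs2 (solubility = 9.00 mM, k = 1.41 h⁻¹)
    partner + protic impurity → quenched reagent (k = 9.25 M⁻¹ h⁻¹)
    partner → decomposed reagent (k = 0.0349 h⁻¹)
    partner + right-handed substrate → right-handed product (k = 2.34 M⁻¹ h⁻¹)

North-east leads south-west because of its larger charge of solid reagent: with north-east's equivalents, south-west's excess goes from 12.6% to 30.6%. In north-east the partner falls from 8.20 mM after 20.0 h to 1.63 mM after 40.0 h, yet the factor still turns the flask's 28.7% of right-handed substrate into 15.6% of left-handed substrate and an excess of 29.6%. My scaled right-handed figure for north-east was higher than that flask's.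

In the neighbour of south-west with 3.80 equiv of solid reagent, 24.2% of right-handed substrate gives by the factor 10.9% of left-handed substrate and an excess of 37.9%. The computed neighbour holds 10.6% of left-handed substrate and shows an excess of 39.1%.

All runs were computed with constants of no real substance; noise was put on by code.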